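The coupling partner, charged at 0.600 equiv on the left-handed substrate but able to react with either mirror form, pays for at most 30.0% of the two substrates together, which makes it the limiting reagent, so I looked for what happens to it on the way to the 20% asked about.

| flask | left-handed substrate | right-handed substrate | coupling partner | free catalyst | remark |
|---|---|---|---|---|---|
| alpha | 0.20 M | 0.20 M | 0.60 equiv | 0.17 mol% | run made earlier |
| zeta | 0.20 M | 0.20 M | 0.60 equiv | 0.66 mol% | run made earlier |
| flask | 0.20 M | 0.20 M | 0.600 equiv | 0.33 mol% |  |

| run | time / min | left-handed product / % | left-handed substrate / % |
|---|---|---|---|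
| alpha | 0.167 | 4.5 | 46.6 |
| alpha | 0.417 | 7.7 | 43.3 |
| alpha | 0.667 | 9.2 | 38.8 |
| alpha | 1.00 | 14.5 | 37.8 |
| alpha | 1.50 | 15.4 | 36.5 |
| alpha | 2.00 | 13.5 | 33.8 |
| alpha | 2.50 | 14.5 | 35.0 |
| zeta | 0.167 | 11.4 | 39.0 |
| zeta | 0.417 | 16.8 | 34.2 |
| zeta | 0.667 | 16.7 | 33.2 |
| zeta | 1.00 | 16.0 | 33.6 |
| zeta | 1.50 | 17.5 | 33.0 |
| zeta | 2.00 | 17.6 | 33.4 |
| zeta | 2.50 | 16.0 | 32.9 |

(each reading ± 1 percentage point)

* factor on the rate of making left-handed product when 20% of the left-handed substrate and right-handed substrate together are converted if free catalyst is charged twice over
* factor on the rate when 20% of the left-handed substrate and right-handed substrate together are converted if free catalyst is charged at 3 mol% instead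

- free catalyst is single-handed; left-handed substrate and right-handed substrate are mirror images of each other, charged as a racemate, each of them at the stated concentration
- the numbers in the tables scatter by 1 percentage point (one standard deviation)

From 1.00 min on, alpha held a mean of 14.5% of left-handed product and zeta 16.8%. I first doubted this gap of 2.3 percentage points, but the scatter of such a difference of means is 0.71 points, so the gap stands at about 3.25 times its scatter, and I kept it as a reading of moderate weight. My reading was that the partner also decays on a clock the catalyst doesn't set. If I take use and decay both as proportional to the partner present, and use also as proportional to loading, the curve drops out: the ratio of partner decayed to partner used stays constant through a run and varies inversely with loading. Alpha's ratio then comes to 0.227, and the product of this ratio and the loading, the loss loading 0.0385%, carries to other flasks under the same assumptions.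

The flask should have a ratio of 0.117, which means 10.4% of the partner it consumes goes to decay, so at 20% it keeps 25.6% of its charge, while at 3 mol% the ratio is 0.0128 and 32.5% remains. Taking the rate as loading times partner left, I reckoned 2.30 for doubling and 11.6 for 3 mol%, though this holds the catalyst's distribution fixed, which I couldn't test. The forecast, taking the rate as “first order in catalyst at fixed composition”, gave 2 (1.7 to 2.2) and 9.1 (5.5 to 10.5), so my second figure stood above its range.

The simulation gives 2.23 and 12.3.

    free catalyst + left-handed substrate ⇌ catalyst intermediate A (K = 35.0 L mol⁻¹, k = 1300 L mol⁻¹ s⁻¹)
    coupling partner → decomposed reagent (k = 0.00280 s⁻¹)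
    coupling partner + catalyst intermediate B → free catalyst + right-handed product (k = 48.0 L mol⁻¹ s⁻¹)
    free catalyst + right-handed substrate ⇌ catalyst intermediate B (K = 100 L mol⁻¹, k = 170 L mol⁻¹ s⁻¹)
    coupling partner + catalyst intermediate A → free catalyst + left-handed product (k = 98.0 L mol⁻¹ s⁻¹)

In the flask, decomposed reagent reached 0.00753 M after 2.50 min, which is 6.28% of the partner charge, against the 10.4% reckoned from the loss loading. At that time the partner's half-life by the step to left-handed product, 0.79 min, is shorter than the 4.13 min of its decay. At 3 mol%, the reckoned 11.6 lies below the simulated 12.3, and catalyst intermediate A at 20% conversion is 35.8% of the catalyst there, against 33.5% in the flask.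

The numbers in the tables are simulated for substances that don't exist; noise was put on by code.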